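## Retrosynthetic overview

1. Target = upper (2S,4S)-flavan joined C4'–C6 to a lower (2R,3R,4R)-flavan-3,4-diol (C2-aryl, 3-OH and 4-OH all cis); last disconnection is six benzyl ethers, and C3 comes from hydride delivery to a flavan-3-one flanked by cis 2-aryl and 4-acyloxy groups.
2. The C4 oxygen comes from an enol formate: epoxidation anti to the 2-aryl group, then a 1,2-acyloxy shift that puts oxygen on C4 syn to the aryl group; the enol formate comes from Baeyer–Villiger oxidation of a 2H-chromene-3-carbaldehyde (formyl carbon exchanged for the C3 oxygen).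
3. Key disconnection: lower ring C by C3–C4 aldol closure after O1–C2 oxa-Michael addition, from salicylaldehyde 10 and cinnamaldehyde 11 under chiral amine catalysis. Enabling feature: O1 (on C8a) and C4 (on C4a) are ortho on lower ring A (a latent salicylaldehyde), C2 is a benzylic ether carbon, and C3 bears an oxygen that can be traced back to a formyl group, which makes C3 an enamine nucleophile.
4. C4'–C6 bond: Friedel–Crafts alkylation of pyrogallol by the upper flavan-4-ol (2',4'-trans), then formylation ortho to the future O1; upper unit from gallacetophenone and 4-(benzyloxy)benzaldehyde via chalcone, flavanone and a kinetic resolution by transfer hydrogenation.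
5. Ring order: upper ring C' (step 3), then lower ring C (step 9).

Key step: step 9

Remarks:
- Unprimed locants refer to the lower flavan-3,4-diol unit, primed locants to the upper flavan unit. "Fl" = 7,8-bis(benzyloxy)-2-[4-(benzyloxy)phenyl]chroman-4-yl with (2'S) and 2',4'-trans geometry.
- The CIP descriptor of C4' is S in 8, 9 and 19 and R in 10 and 12–18. This is only because benzylation of the neighbouring ring oxygen changes the priority order at C4'; the geometry never changes.
- Assumption: 1, 3, 7 and the named reagents are commercial.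

## Route

Step 1
Reactants: 1 1-(2,3,4-trihydroxyphenyl)ethanone (gallacetophenone)
Product: 2 1-[3,4-bis(benzyloxy)-2-hydroxyphenyl]ethanone
Conditions: BnBr (2.1 equiv), K2CO3 (2.2 equiv), DMF, rt
Reagents that add atoms: benzyl bromide BrCc1ccccc1
Why: Williamson etherification; the 2-hydroxyl is hydrogen-bonded to the acetyl carbonyl and least nucleophilic, so two equivalents of benzyl bromide should alkylate only O3 and O4.

Step 2
Reactants: 2 1-[3,4-bis(benzyloxy)-2-hydroxyphenyl]ethanone; 3 4-(benzyloxy)benzaldehyde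
Product: 4 (E)-1-[3,4-bis(benzyloxy)-2-hydroxyphenyl]-3-[4-(benzyloxy)phenyl]prop-2-en-1-one
Conditions: KOH (aq), EtOH, rt
Reagents that add atoms: none
Why: Claisen–Schmidt aldol condensation of the methyl ketone enolate with a non-enolisable aldehyde; the (E)-enone forms under thermodynamic control.

Step 3
Reactants: 4 (E)-2'-hydroxychalcone
Product: 5 rac-7,8-bis(benzyloxy)-2-[4-(benzyloxy)phenyl]chroman-4-one
Conditions: NaOAc, EtOH, reflux
Reagents that add atoms: none
Why: Chalcone–flavanone isomerisation (intramolecular oxa-Michael addition of the 2'-phenoxide) closes ring C'; with no chiral influence the racemate forms.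

Step 4
Reactants: 5 rac-7,8-bis(benzyloxy)-2-[4-(benzyloxy)phenyl]chroman-4-one
Product: 6 (2S,4S)-7,8-bis(benzyloxy)-2-[4-(benzyloxy)phenyl]chroman-4-ol (2,4-cis)
Conditions: RuCl[(S,S)-TsDPEN](p-cymene) (1 mol %), HCO2H–Et3N (5:2), EtOAc, 40 °C, stopped near half conversion
Reagents that add atoms: none
Why: Noyori–Ikariya asymmetric transfer hydrogenation run as a kinetic resolution: the (S,S) catalyst delivers hydride to the face that gives the (4S) carbinol, which for the (2S) ketone is also the face anti to the 2-aryl group (matched case), so (2S,4S)-6 should form fast while the (2R) ketone stays unreduced and is separated; C2' is selected, not created.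

Step 5
Reactants: 6 (2S,4S)-7,8-bis(benzyloxy)-2-[4-(benzyloxy)phenyl]chroman-4-ol; 7 benzene-1,2,3-triol
Product: 8 4-[(2S,4S)-Fl]benzene-1,2,3-triol (2',4'-trans)
Conditions: BF3·OEt2 (0.2 equiv), pyrogallol in eightfold excess, 1,4-dioxane, rt, under N2
Reagents that add atoms: none
Why: Friedel–Crafts alkylation with loss of water: acid ionises the benzylic C4' hydroxyl (cation stabilised by O1' and O7'); excess pyrogallol outcompetes the benzylated ring A' and attacks through its C4 (ortho and para to hydroxyls) along the axial trajectory anti to the equatorial 2'-aryl group, which should give mainly the 2',4'-trans isomer, the cis isomer being removed by chromatography.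

Step 6
Reactants: 8 4-[(2S,4S)-Fl]benzene-1,2,3-triol
Product: 9 2,3,4-trihydroxy-5-[(2S,4S)-Fl]benzaldehyde
Conditions: (chloromethylene)dimethyliminium chloride (1.2 equiv), MeCN, 0 °C to rt; then aq NaOAc
Reagents that add atoms: (chloromethylene)dimethyliminium chloride C[N+](C)=CCl.[Cl-]; water O
Why: Vilsmeier–Haack formylation: the free triol ring is far more nucleophilic than the benzylated rings, and on it only C6 is ortho to one hydroxyl and para to another, so the formyl group should enter ortho to the future O1.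

Step 7
Reactants: 9 2,3,4-trihydroxy-5-[(2S,4S)-Fl]benzaldehyde
Product: 10 3,4-bis(benzyloxy)-2-hydroxy-5-[(2S,4R)-Fl]benzaldehyde
Conditions: BnBr (2.1 equiv), K2CO3 (2.2 equiv), DMF, rt
Reagents that add atoms: benzyl bromide BrCc1ccccc1
Why: Williamson etherification with the same chelation control as in step 1: the 2-hydroxyl is hydrogen-bonded to the formyl group, so O3 and O4 are benzylated and the phenol needed for ring closure stays free.

Step 8
Reactants: 3 4-(benzyloxy)benzaldehyde
Product: 11 (E)-3-[4-(benzyloxy)phenyl]prop-2-enal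
Conditions: Ph3P=CHCHO, toluene, 80 °C
Reagents that add atoms: (triphenylphosphoranylidene)acetaldehyde O=CC=P(c1ccccc1)(c1ccccc1)c1ccccc1
Why: Wittig olefination with a stabilised ylide gives the (E)-enal.

Step 9
Reactants: 10 3,4-bis(benzyloxy)-2-hydroxy-5-[(2S,4R)-Fl]benzaldehyde; 11 (E)-3-[4-(benzyloxy)phenyl]prop-2-enal
Product: 14 (2R)-7,8-bis(benzyloxy)-2-[4-(benzyloxy)phenyl]-6-[(2S,4R)-Fl]-2H-chromene-3-carbaldehyde, via enamine 12 (not isolated), via iminium alkoxide 13 (not isolated)
Conditions: (S)-α,α-diphenylprolinol trimethylsilyl ether (20 mol %), 2-nitrobenzoic acid (20 mol %), toluene, rt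
Reagents that add atoms: none
Why: The amine condenses with enal 11 to an (E)-iminium ion; the only free phenol of 10 (O1, the other ring-A oxygens being benzylated) adds to its β-carbon (oxa-Michael addition, enamine 12), and the enamine carbon, the future C3, then attacks the ortho formyl carbon, the future C4, in an intramolecular aldol addition (13) that forms the C3–C4 bond and closes lower ring C, after which loss of water and hydrolysis of the unsaturated iminium ion release 14 and the catalyst. The closest known reaction type is the amine-catalysed domino oxa-Michael/aldol condensation of salicylaldehydes with cinnamaldehydes to 2-aryl-2H-chromene-3-carbaldehydes. Ring C closes in a 6-(enolexo)-exo-trig mode. C2 is the only new stereocentre that survives; it is set in the oxa-Michael step by the catalyst, whose CPh2(OSiMe3) group shields one face of the iminium ion so that oxygen enters on the open Si face and should give (2R), while C3 and C4 end trigonal and need no control here. The step needs chemoselectivity between two aldehydes and three ring-A oxygens: only 11 can form a conjugated iminium ion and an enamine, only O1 is unprotected, and its ortho relation to the formyl group makes the six-membered aldol closure the only cyclisation available. The acid co-catalyst speeds iminium turnover so that ring closure and dehydration, which make the process irreversible, follow the reversible oxa-Michael step before the ee can erode.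

Step 10
Reactants: 14 (2R)-2H-chromene-3-carbaldehyde
Product: 15 (2R)-7,8-bis(benzyloxy)-2-[4-(benzyloxy)phenyl]-6-[(2S,4R)-Fl]-2H-chromen-3-yl formate
Conditions: mCPBA (1.1 equiv), CH2Cl2, 0 °C
Reagents that add atoms: mCPBA O=C(OO)c1cccc(Cl)c1
Why: Baeyer–Villiger oxidation: in the Criegee adduct the electron-rich alkenyl group migrates in preference to hydrogen, so the formyl carbon leaves the ring and C3 gains its oxygen as an enol formate; C2 is not touched.

Step 11
Reactants: 15 (2R)-2H-chromen-3-yl formate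
Product: 17 (2R,4R)-7,8-bis(benzyloxy)-2-[4-(benzyloxy)phenyl]-6-[(2S,4R)-Fl]-3-oxochroman-4-yl formate, via epoxide 16 (not isolated)
Conditions: dimethyldioxirane (1.1 equiv), acetone–CH2Cl2, −40 to 0 °C, then rt; used crude
Reagents that add atoms: dimethyldioxirane CC1(C)OO1
Why: Epoxidation of the electron-rich enol ester on the face anti to the 2-aryl group, then the known rearrangement of enol ester epoxides: the formyl carbonyl oxygen, held on the aryl face, opens the benzylic C4–O bond from the rear (C4 is activated by O1 and O7), so the acyloxy group shifts suprafacially from C3 to C4, C4 receives oxygen syn to the aryl group (4R) and C3 becomes the ketone.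

Step 12
Reactants: 17 (2R,4R)-3-oxochroman-4-yl formate
Product: 18 (2R,3R,4R)-7,8-bis(benzyloxy)-2-[4-(benzyloxy)phenyl]-6-[(2S,4R)-Fl]chroman-3,4-diol
Conditions: LiBH(s-Bu)3 (3.5 equiv), THF, −78 °C; then H2O
Reagents that add atoms: none
Why: The bulky borohydride should attack the ketone from the face opposite both flanking substituents (2-aryl and 4-formyloxy are cis), as in the known reduction of flavan-3-ones to 2,3-cis-flavan-3-ols, setting (3R); excess hydride also reduces the formate off O4.

Step 13
Reactants: 18 hexa-O-benzyl diol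
Product: 19 (2R,3R,4R)-6-[(2S,4S)-7,8-dihydroxy-2-(4-hydroxyphenyl)chroman-4-yl]-2-(4-hydroxyphenyl)chroman-3,4,7,8-tetrol (CNP0209379.1)
Conditions: H2 (1 atm), Pd(OH)2/C, THF–MeOH, rt, neutral, stopped at full debenzylation
Reagents that add atoms: none
Why: Hydrogenolysis of the six aryl benzyl ethers; the primary O–CH2Ph bonds should cleave much faster than the hindered secondary benzylic C2–O1, C2'–O1' and C4–OH bonds under neutral conditions, so no stereocentre is affected.

## Compound list

1 | 1-(2,3,4-trihydroxyphenyl)ethanone | CC(=O)c1ccc(O)c(O)c1O | starting material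
2 | 1-[3,4-bis(benzyloxy)-2-hydroxyphenyl]ethanone | CC(=O)c1ccc(OCc2ccccc2)c(OCc2ccccc2)c1O | intermediate
3 | 4-(benzyloxy)benzaldehyde | O=Cc1ccc(OCc2ccccc2)cc1 | starting material
4 | (E)-1-[3,4-bis(benzyloxy)-2-hydroxyphenyl]-3-[4-(benzyloxy)phenyl]prop-2-en-1-one | O=C(/C=C/c1ccc(OCc2ccccc2)cc1)c1ccc(OCc2ccccc2)c(OCc2ccccc2)c1O | intermediate
5 | rac-7,8-bis(benzyloxy)-2-[4-(benzyloxy)phenyl]chroman-4-one (racemate) | O=C1CC(c2ccc(OCc3ccccc3)cc2)Oc2c1ccc(OCc1ccccc1)c2OCc1ccccc1 | intermediate
6 | (2S,4S)-7,8-bis(benzyloxy)-2-[4-(benzyloxy)phenyl]chroman-4-ol | c1ccccc1COc1ccc([C@@H]2C[C@H](O)c3ccc(OCc4ccccc4)c(OCc4ccccc4)c3O2)cc1 | intermediate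
7 | benzene-1,2,3-triol (pyrogallol) | Oc1cccc(O)c1O | starting material
8 | 4-[(2S,4S)-Fl]benzene-1,2,3-triol | c1ccccc1COc1ccc([C@@H]2C[C@@H](c3ccc(O)c(O)c3O)c3ccc(OCc4ccccc4)c(OCc4ccccc4)c3O2)cc1 | intermediate
9 | 2,3,4-trihydroxy-5-[(2S,4S)-Fl]benzaldehyde | c1ccccc1COc1ccc([C@@H]2C[C@@H](c3cc(C=O)c(O)c(O)c3O)c3ccc(OCc4ccccc4)c(OCc4ccccc4)c3O2)cc1 | intermediate
10 | 3,4-bis(benzyloxy)-2-hydroxy-5-[(2S,4R)-Fl]benzaldehyde | c1ccccc1COc1ccc([C@@H]2C[C@@H](c3cc(C=O)c(O)c(OCc4ccccc4)c3OCc3ccccc3)c3ccc(OCc4ccccc4)c(OCc4ccccc4)c3O2)cc1 | intermediate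
11 | (E)-3-[4-(benzyloxy)phenyl]prop-2-enal | O=C/C=C/c1ccc(OCc2ccccc2)cc1 | intermediate
12 | oxa-Michael adduct as (E)-enamine of the (S)-catalyst: aryl ether of 10 at the β-carbon of 11, ether carbon arranged as C2 of 14 | c1ccccc1COc1ccc([C@@H]2C[C@@H](c3cc(C=O)c(c(OCc4ccccc4)c3OCc3ccccc3)O[C@H](c3ccc(OCc4ccccc4)cc3)/C=C/N3CCC[C@H]3C(O[Si](C)(C)C)(c3ccccc3)c3ccccc3)c3ccc(OCc4ccccc4)c(OCc4ccccc4)c3O2)cc1 | intermediate (not isolated)
13 | aldol adduct as zwitterionic iminium alkoxide (4-oxidochroman-3-yl methylidene pyrrolidinium; C2 as in 14, C3 and C4 undefined) | c1ccccc1COc1ccc([C@@H]2C[C@@H](c3cc4c(c(OCc5ccccc5)c3OCc3ccccc3)O[C@H](c3ccc(OCc5ccccc5)cc3)C(C=[N+]3CCC[C@H]3C(O[Si](C)(C)C)(c3ccccc3)c3ccccc3)C4[O-])c3ccc(OCc4ccccc4)c(OCc4ccccc4)c3O2)cc1 | intermediate (not isolated)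
14 | (2R)-7,8-bis(benzyloxy)-2-[4-(benzyloxy)phenyl]-6-[(2S,4R)-Fl]-2H-chromene-3-carbaldehyde | c1ccccc1COc1ccc([C@@H]2C[C@@H](c3cc4c(c(OCc5ccccc5)c3OCc3ccccc3)O[C@H](c3ccc(OCc5ccccc5)cc3)C(C=O)=C4)c3ccc(OCc4ccccc4)c(OCc4ccccc4)c3O2)cc1 | intermediate
15 | (2R)-7,8-bis(benzyloxy)-2-[4-(benzyloxy)phenyl]-6-[(2S,4R)-Fl]-2H-chromen-3-yl formate | c1ccccc1COc1ccc([C@@H]2C[C@@H](c3cc4c(c(OCc5ccccc5)c3OCc3ccccc3)O[C@H](c3ccc(OCc5ccccc5)cc3)C(OC=O)=C4)c3ccc(OCc4ccccc4)c(OCc4ccccc4)c3O2)cc1 | intermediate
16 | (2R,3R,4S)-3,4-epoxy-3-formyloxy derivative of the chroman (oxirane oxygen anti to the 2-aryl group) | c1ccccc1COc1ccc([C@@H]2C[C@@H](c3cc4c(c(OCc5ccccc5)c3OCc3ccccc3)O[C@H](c3ccc(OCc5ccccc5)cc3)[C@@]3(OC=O)O[C@H]34)c3ccc(OCc4ccccc4)c(OCc4ccccc4)c3O2)cc1 | intermediate (not isolated)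
17 | (2R,4R)-7,8-bis(benzyloxy)-2-[4-(benzyloxy)phenyl]-6-[(2S,4R)-Fl]-3-oxochroman-4-yl formate (2,4-cis) | c1ccccc1COc1ccc([C@@H]2C[C@@H](c3cc4c(c(OCc5ccccc5)c3OCc3ccccc3)O[C@H](c3ccc(OCc5ccccc5)cc3)C(=O)[C@@H]4OC=O)c3ccc(OCc4ccccc4)c(OCc4ccccc4)c3O2)cc1 | intermediate
18 | (2R,3R,4R)-7,8-bis(benzyloxy)-2-[4-(benzyloxy)phenyl]-6-[(2S,4R)-Fl]chroman-3,4-diol (all-cis) | c1ccccc1COc1ccc([C@@H]2C[C@@H](c3cc4c(c(OCc5ccccc5)c3OCc3ccccc3)O[C@H](c3ccc(OCc5ccccc5)cc3)[C@H](O)[C@@H]4O)c3ccc(OCc4ccccc4)c(OCc4ccccc4)c3O2)cc1 | intermediate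
19 | (2R,3R,4R)-6-[(2S,4S)-7,8-dihydroxy-2-(4-hydroxyphenyl)chroman-4-yl]-2-(4-hydroxyphenyl)chroman-3,4,7,8-tetrol | Oc1ccc([C@@H]2C[C@@H](c3cc4c(c(O)c3O)O[C@H](c3ccc(O)cc3)[C@H](O)[C@@H]4O)c3ccc(O)c(O)c3O2)cc1 | target

## Summary

Total step count: 13. Longest linear sequence: 12 steps (steps 1–7 and 9–13; step 8 is a one-step branch).

Three steps most likely to fail:

1. Step 11. What may go wrong: the labile epoxide may open by a competing path in which the epoxide oxygen stays on C4 (retention, giving the 2,4-trans acyloxy ketone), or the benzylic cation may decompose or be over-oxidised. Fallback: it sets out from 15. N-bromosuccinimide in wet THF at −20 °C should brominate the enol formate on the face anti to the 2-aryl group with loss of the formyl group, giving the (2R,4S)-4-bromo-3-ketone F1. SN2 displacement of the α-keto bromide with HCO2Na in DMF at 0 °C inverts C4 and returns to the route at 17.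

2. Step 9. What may go wrong: slow iminium formation and aldol closure with two electron-rich partners, and erosion of ee by reversible oxa-Michael addition. Fallback: it sets out from 10 and uses nitro instead of formyl as the activating group. Aldehyde 3 is condensed with nitromethane (NH4OAc, AcOH, heat) to the nitroalkene F2. The known amine-catalysed asymmetric tandem oxa-Michael–Henry condensation of 10 with F2 (chiral pyrrolidine-based catalyst with salicylic acid, catalyst enantiomer chosen for 2R) then closes ring C through the same C3–C4 bond and gives the (2R)-3-nitro-2H-chromene F3. Nucleophilic epoxidation (t-BuOOH, DBU, THF, 0 °C) anti to the 2-aryl group gives the nitro epoxide F4. HCO2Na in DMF opens F4 at C4 with inversion and expels nitrite, returning to the route at 17 (14–16 are bypassed).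

3. Step 6. What may go wrong: competing formylation of the benzylated ring A' or of the second free position of the triol ring, O-formylation, and air oxidation of the triol during handling. Fallback: it sets out from 6 and comes back at 9. The Friedel–Crafts alkylation of step 5 is run directly on commercial 2,3,4-trihydroxybenzaldehyde (O=Cc1ccc(O)c(O)c1O, large excess, BF3·OEt2, 1,4-dioxane); its C5 is the only position ortho and para to hydroxyls and meta to the formyl group, so the formyl group is carried in with the nucleophile and 8 is bypassed. This fallback makes no new compound (F0).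

Further compounds

F1 | step 11 | (2R,4S)-7,8-bis(benzyloxy)-2-[4-(benzyloxy)phenyl]-4-bromo-6-[(2S,4R)-Fl]chroman-3-one (bromine anti to the 2-aryl group) | c1ccccc1COc1ccc([C@@H]2C[C@@H](c3cc4c(c(OCc5ccccc5)c3OCc3ccccc3)O[C@H](c3ccc(OCc5ccccc5)cc3)C(=O)[C@H]4Br)c3ccc(OCc4ccccc4)c(OCc4ccccc4)c3O2)cc1
F2 | step 9 | (E)-1-(benzyloxy)-4-(2-nitroethenyl)benzene | [O-][N+](=O)/C=C/c1ccc(OCc2ccccc2)cc1
F3 | step 9 | (2R)-7,8-bis(benzyloxy)-2-[4-(benzyloxy)phenyl]-6-[(2S,4R)-Fl]-3-nitro-2H-chromene | c1ccccc1COc1ccc([C@@H]2C[C@@H](c3cc4c(c(OCc5ccccc5)c3OCc3ccccc3)O[C@H](c3ccc(OCc5ccccc5)cc3)C([N+](=O)[O-])=C4)c3ccc(OCc4ccccc4)c(OCc4ccccc4)c3O2)cc1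
F4 | step 9 | (2R,3S,4S)-3,4-epoxy-3-nitro derivative of the chroman (oxirane oxygen anti to the 2-aryl group) | c1ccccc1COc1ccc([C@@H]2C[C@@H](c3cc4c(c(OCc5ccccc5)c3OCc3ccccc3)O[C@H](c3ccc(OCc5ccccc5)cc3)[C@@]3([N+](=O)[O-])O[C@H]34)c3ccc(OCc4ccccc4)c(OCc4ccccc4)c3O2)cc1
F0 | step 6 | none | none
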